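**Retrosynthetic overview**
1. Ring C (the 4-pyranone) is closed last. Phloroglucinol condenses thermally with an α-prenyl-β-keto ester, forming C4–C4a and O1–C2. A final Si–O cleavage then gives Kuwanon A.
2. The key bond is C2–C3. A σ-acyl radical is generated from the formyl C–H of a chromene-8-carbaldehyde and coupled with BrCH2CO2Me. The C3–prenyl bond is then made by alkylating the isolated β-keto ester.
3. The chromene aldehyde comes from resorcinol by formylation, chelation-controlled 4-O-silylation, 2-O-(1,1-dimethylpropargyl)ation and aromatic Claisen/oxa-6π. This sequence forces the pyran onto the oxygen ortho to the future C2.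
4. Phloroglucinol (ring A) comes from resorcinol by meta C–H borylation/oxidation.
5. Ring order: both benzene rings come from resorcinol, the dimethylpyran is formed first, and pyranone C is formed last.

Assumption: Kuwanon A has no stereocentre and no E/Z-stereogenic alkene, so it is achiral and no enantioselective step is needed.

**Step 1**
Reactants: 1 resorcinol
Product: 2 phloroglucinol (benzene-1,3,5-triol)
Conditions: HBpin (2.2 equiv), THF, rt (–H2); then [Ir(OMe)(cod)]2 (1.5 mol %), dtbpy (3 mol %), B2pin2 (0.7 equiv), 80 °C; then 30 % H2O2, pH 7 buffer, 0 °C; dilute HCl work-up (one pot)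
Reagents that add atoms: hydrogen peroxide, OO (supplies the new O)
Why: This is a sterically controlled Ir-catalysed C–H borylation/oxidation in which the transient bis(O-Bpin) ether leaves C5–H as the only C–H not ortho to a substituent, and oxidation plus hydrolysis then reveal the 1,3,5-triol.

**Step 2**
Reactants: 1 resorcinol
Product: 3 2,4-dihydroxybenzaldehyde
Conditions: POCl3, DMF, MeCN, –15 → 25 °C; then H2O, 50 °C
Reagents that add atoms: DMF, CN(C)C=O (formyl carbon); water, O (carbonyl oxygen)
Why: Vilsmeier–Haack formylation occurs at C4 of resorcinol, the position para to one OH and ortho to the other.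

**Step 3**
Reactants: 3 2,4-dihydroxybenzaldehyde
Product: 4 2-hydroxy-4-[(triisopropylsilyl)oxy]benzaldehyde
Conditions: TIPSCl (1.05 equiv), imidazole, CH2Cl2, 0 °C
Reagents that add atoms: TIPSCl, CC(C)[Si](Cl)(C(C)C)C(C)C
Why: In this chemoselective silylation the 2-OH is tied up in the O–H···O=C chelate, so only the free and more acidic 4-OH reacts.

**Step 4**
Reactants: 4 2-hydroxy-4-[(triisopropylsilyl)oxy]benzaldehyde; 5 3-chloro-3-methylbut-1-yne
Product: 6 2-[(2-methylbut-3-yn-2-yl)oxy]-4-[(triisopropylsilyl)oxy]benzaldehyde
Conditions: DBU, CuCl2·2H2O (1 mol %), MeCN, 0 °C → rt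
Reagents that add atoms: none (new atoms come from 5)
Why: Cu-catalysed propargylic etherification via a Cu-acetylide/allenylidene alkylates the only free phenol, even though it is hindered and chelated, and the essentially anhydrous low-temperature conditions spare the aryl O–TIPS group.

**Step 5**
Reactants: 6 2-[(2-methylbut-3-yn-2-yl)oxy]-4-[(triisopropylsilyl)oxy]benzaldehyde
Product: 7 2,2-dimethyl-5-[(triisopropylsilyl)oxy]-2H-chromene-8-carbaldehyde
Conditions: N,N-diethylaniline, 190 °C, 2 h
Reagents that add atoms: none
Why: An aromatic propargyl Claisen cascade ([3,3], enolisation, 1,5-H shift, oxa-6π) must end at C3, the only free ortho carbon, so the pyran O lies ortho to CHO and the silyloxy group para to it.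

**Step 6 (key step)**
Reactants: 7 2,2-dimethyl-5-[(triisopropylsilyl)oxy]-2H-chromene-8-carbaldehyde (1.5 equiv, excess recovered on chromatography); 8 methyl bromoacetate (1.0 equiv, limiting)
Product: 9 methyl 3-{2,2-dimethyl-5-[(triisopropylsilyl)oxy]-2H-chromen-8-yl}-3-oxopropanoate (isolated)
Conditions: (n-Bu4N)4W10O32 (3 mol %), NiBr2·dme/dtbbpy (10 mol %), K2HPO4, MeCN, 390 nm LEDs, rt
Reagents that add atoms: none (new atoms come from 8)
Why: Proposed new method: excited decatungstate abstracts the weak, hydridic formyl H of 7 (which has no allylic or α-oxy C–H to compete), the non-decarbonylating σ-aroyl radical is captured by the Ni(II) C-enolate formed by oxidative addition of 8, reductive elimination from Ni(III) forges C2–C3, and reduced decatungstate returns Ni(I) to Ni(0), while the electron-poor α-C–H of product 9 is polarity-mismatched for further HAT; the closest known reaction type is HAT/nickel dual-catalysed aldehyde C–H alkylation with unactivated alkyl bromides to give ketones, extended here to an α-bromo ester.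

**Step 7**
Reactants: 9 methyl 3-{2,2-dimethyl-5-[(triisopropylsilyl)oxy]-2H-chromen-8-yl}-3-oxopropanoate; 10 prenyl bromide (1-bromo-3-methylbut-2-ene, 1.05 equiv)
Product: 11 methyl 2-{2,2-dimethyl-5-[(triisopropylsilyl)oxy]-2H-chromene-8-carbonyl}-5-methylhex-4-enoate (racemic)
Conditions: K2CO3, n-Bu4NI (cat.), dry MeCN, 45 °C
Reagents that add atoms: none (new atoms come from 10)
Why: In this β-keto ester enolate C-alkylation (SN2 at the primary allylic carbon, giving the linear prenyl group), the prenyl allylic C–H bonds are introduced only after the HAT step, and the new C3 stereocentre is racemic and labile and is erased when ring C aromatises in step 8.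

**Step 8**
Reactants: 11 methyl 2-{2,2-dimethyl-5-[(triisopropylsilyl)oxy]-2H-chromene-8-carbonyl}-5-methylhex-4-enoate; 2 phloroglucinol (2 equiv)
Product: 12 5,7-dihydroxy-2-{2,2-dimethyl-5-[(triisopropylsilyl)oxy]-2H-chromen-8-yl}-3-(3-methylbut-2-en-1-yl)-4H-chromen-4-one
Conditions: neat melt under Ar, microwave, 240 °C, 8–10 min, open to vent MeOH/H2O (or Ph2O, 250 °C)
Reagents that add atoms: none
Why: In this Mentzer chromone synthesis (catalyst-free thermal phenol/β-keto ester condensation) 11 loses MeOH to an α-oxoketene that acylates the symmetrical, strongly C-nucleophilic triol at carbon (C4–C4a), after which the ortho OH condenses with the aryl ketone (O1–C2, –H2O), so only one regioisomer can form and the acid-sensitive alkenes never meet an added Lewis or Brønsted acid.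

**Step 9**
Reactants: 12 4'-O-TIPS Kuwanon A
Product: 13 Kuwanon A
Conditions: TBAF (1.1 equiv), AcOH (1.1 equiv), THF, 0 °C, 15 min
Reagents that add atoms: none
Why: Buffered fluoride desilylation of the aryl silyl ether leaves the prenyl and chromene alkenes untouched and also removes any silyl group scrambled onto ring A during the melt.

**Compound list**
1 | resorcinol | Oc1cccc(O)c1 | starting material
2 | phloroglucinol | Oc1cc(O)cc(O)c1 | intermediate
3 | 2,4-dihydroxybenzaldehyde | O=Cc1ccc(O)cc1O | intermediate
4 | 2-hydroxy-4-(triisopropylsilyloxy)benzaldehyde | O=Cc1ccc(O[Si](C(C)C)(C(C)C)C(C)C)cc1O | intermediate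
5 | 3-chloro-3-methylbut-1-yne | C#CC(C)(C)Cl | starting material
6 | 2-(2-methylbut-3-yn-2-yloxy)-4-(triisopropylsilyloxy)benzaldehyde | O=Cc1ccc(O[Si](C(C)C)(C(C)C)C(C)C)cc1OC(C)(C)C#C | intermediate
7 | 2,2-dimethyl-5-(triisopropylsilyloxy)-2H-chromene-8-carbaldehyde | O=Cc1ccc(O[Si](C(C)C)(C(C)C)C(C)C)c2C=CC(C)(C)Oc12 | intermediate
8 | methyl bromoacetate | COC(=O)CBr | starting material
9 | methyl 3-[2,2-dimethyl-5-(triisopropylsilyloxy)-2H-chromen-8-yl]-3-oxopropanoate | COC(=O)CC(=O)c1ccc(O[Si](C(C)C)(C(C)C)C(C)C)c2C=CC(C)(C)Oc12 | intermediate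
10 | prenyl bromide (1-bromo-3-methylbut-2-ene) | CC(C)=CCBr | starting material
11 | methyl 2-[2,2-dimethyl-5-(triisopropylsilyloxy)-2H-chromene-8-carbonyl]-5-methylhex-4-enoate (racemic) | COC(=O)C(CC=C(C)C)C(=O)c1ccc(O[Si](C(C)C)(C(C)C)C(C)C)c2C=CC(C)(C)Oc12 | intermediate
12 | 4'-O-TIPS Kuwanon A | CC(C)=CCc1c(-c2ccc(O[Si](C(C)C)(C(C)C)C(C)C)c3c2OC(C)(C)C=C3)oc2cc(O)cc(O)c2c1=O | intermediate
13 | Kuwanon A | CC(C)=CCc1c(-c2ccc(O)c3c2OC(C)(C)C=C3)oc2cc(O)cc(O)c2c1=O | target

**Totals**
Total steps: 9.
Longest linear sequence: 8 (1 → 3 → 4 → 6 → 7 → 9 → 11 → 12 → 13). Step 1 is a one-step side branch that joins at step 8.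

**Steps most likely to fail, with fallbacks**
- **Step 6.** The risks are:
  - SET or energy-transfer quenching by the electron-rich chromene aldehyde;
  - photochromic ring opening at 390 nm;
  - addition of the electrophilic •CH2CO2Me radical to the chromene C3=C4 bond;
  - alkylation of 9 by residual 8.

  Fallback: abandon formyl C–H activation. Homologate 7 with methyl diazoacetate (SnCl2, Roskamp reaction) to 9 and rejoin the route at step 7.
- **Step 8.** The risks are the 240 °C temperature, hydrolytic decarboxylation of 11, and low reactivity of an α-substituted, ortho-hindered aroylacetate. Fallback: close ring C through a 1,3-diketone at or below 60 °C.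
  - Demethoxycarbonylate 11 (Krapcho) to the homoprenyl ketone.
  - C-acylate this ketone by MgBr2·OEt2/i-Pr2NEt soft enolisation with 2,4,6-tris(silyloxy)benzoyl chloride, which is made from 2 by Kolbe–Schmitt carboxylation and silylation.
  - Finish with fluoride-triggered cyclodehydration.
- **Step 1.** The risks are incomplete or ortho borylation of the bis(O-Bpin) ether, and over-oxidation or difficult isolation of the water-soluble triol. Fallback: build ring A de novo. Condense a dialkyl malonate with itself under sodium mediation to the phloroglucinol dicarboxylate, then hydrolyse and decarboxylate to 2.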